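**Compound numbering used throughout:** 1 3-bromo-1-(triisopropylsilyl)pyrrole; 2 3-bromo-1H-pyrrole; 3 3-bromo-1-(phenylsulfonyl)pyrrole; 4 its 2-lithio derivative; 5 3-bromo-2-iodo-1-(phenylsulfonyl)pyrrole; 6 trimethylsilylacetylene; 7 the mono-coupled 2-alkynyl-3-bromopyrrole; 8 the bis(silylethynyl)pyrrole; 9 2,3-diethynyl-1-(phenylsulfonyl)pyrrole; 10 bromotrichloromethane; 11 the indole-4,7-diyl diradical; 12 4,7-dibromo-1-(phenylsulfonyl)indole; 13 4,7-dibromo-1H-indole; 14 4,7-dibromo-3-chloro-1H-indole; 15 the target.

## Analysis of the target

The target 15 is 2,4,7-tribromo-3-chloro-1H-indole: a benzo-fused pyrrole with no stereocenter, a free N–H, and four halogens of two kinds. The pyrrole half carries bromine at C2 and chlorine at C3; the benzene half carries bromine at C4 and C7 and hydrogen at C5 and C6. C3 and C2 are the positions at which an indole reacts with electrophiles anyway (C3 first, then C2), so these two halogens can be added last, provided chlorine is delivered before bromine. The benzenoid bromines are the hard part: electrophilic bromination of an indole does not select C4 and C7, so these two C–Br bonds must come from the way the six-membered ring is made. 2,3-Dihalo-1H-indoles are sensitive to acid, light and air, which argues for creating that motif only at the very end. The strategy rests on the para relationship of C4–Br and C7–Br across an otherwise unsubstituted C5–C6 edge. That pattern is the footprint of a 1,4-didehydroarene, here the indole-4,7-diyl 11, which the 2,3-diethynylpyrrole 9 generates when its two alkyne termini join to form C5–C6.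

## Retrosynthetic reasoning

**C2–Br (15 to 14).** The C2–Br bond is cut first. With C3 occupied by chlorine and C4 to C7 deactivated by the flanking bromines, C2 is the only nucleophilic carbon left in 14. The forward step is a single electrophilic bromination that must leave the C3–Cl bond untouched. Placing it last keeps the labile 2,3-dihaloindole out of every other operation.

**C3–Cl (14 to 13).** The C3–Cl bond is cut next. The first electrophile on a 2,3-unsubstituted indole goes to C3, so the halogen destined for C3 has to be introduced before the one destined for C2. Chlorination of 13 therefore precedes bromination; the reverse order would give the wrong constitution.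

**N–S (13 to 12).** The nitrogen is re-protected as the phenylsulfonyl amide 12. The group is not needed in the target but is indispensable earlier: it directs metalation, makes the pyrrole electron-poor, and carries no weak C–H bond. Its removal by aqueous base is a routine N–S cleavage that the aryl C–Br bonds tolerate.

**C5–C6, C4–Br and C7–Br (12 to 9 and 10).** This is the key disconnection. Cutting C5–C6 and both benzenoid C–Br bonds of 12 reveals the enediyne 9, in which the pyrrole C2=C3 bond is the ene. Heating 9 should join the two terminal alkyne carbons and leave σ radicals on the inner alkyne carbons, which are C4 and C7 of diradical 11. Each radical takes bromine from its own molecule of 10, so two molecules of 10 are consumed. No other disconnection makes the ring and both C–Br bonds at once, with the halogens placed by the mechanism and not by directing effects. The forward reaction has to cyclize an enediyne whose alkynes are splayed apart by the five-membered ring, and both radical sites must be trapped by bromine and by nothing else.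

**C(sp)–Si (9 to 8).** The terminal alkynes of 9 are masked as trimethylsilyl alkynes in 8. The free diyne is prone to oligomerize, so it is released only immediately before the thermolysis, by mild basic methanolysis that spares the N–S bond.

**Two C(sp2)–C(sp) bonds (8 to 5 and 6).** Both alkynes are attached by palladium/copper-catalysed coupling of two molecules of 6 with the dihalide 5. The C2–I bond reacts first, via the mono-coupled bromide 7, and the C3–Br bond on heating. The two different halogens are not needed for selectivity, since both positions receive the same alkyne; they simply reflect how 5 is made.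

**C2–I (5 to 3).** The C2–I bond is made by deprotonation of 3 with a hindered lithium amide, giving the 2-lithio species 4, followed by electrophilic iodination of the anion. C2–H is the most acidic position because it lies between the sulfonylated nitrogen and the bromine. The forward step must trap this kinetic anion before it relays to C5.

**N-protecting group (3 to 1).** Compound 3 comes from commercial 1, whose bromine is already fixed at C3. A fluoride source removes the silyl group, and the unstable N–H pyrrole 2 is sulfonylated in the same flask.

## Alternatives that were turned down

**Alternative 1: aryne annulation with a dehydroalanine carbamate.** The disconnection is N1–C7a and C3–C3a: the five-membered ring is built onto a benzene that already carries both bromines. In the forward step, fluoride would release 3,6-dibromobenzyne A2 from 3,6-dibromo-2-(trimethylsilyl)phenyl trifluoromethanesulfonate A1. The carbamate nitrogen of methyl 2-[(tert-butoxycarbonyl)amino]acrylate A3 would add, and the aryl anion would close onto the acrylate terminus to give the racemic indoline diester A4.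
- For: the aryne is symmetrical, so there is no regiochemical question; the conditions are ionic and mild; the route is convergent. On mildness it is clearly stronger than a thermolysis near 200 °C.
- Against: the aryl anion formed after N-addition sits ortho to a bromine. Expulsion of bromide to give a second aryne competes with a geometrically awkward 5-endo conjugate addition. A1 needs a silyl group wedged between a triflate and a bromine, which is a multistep preparation in itself. A4 is two oxidation levels and one ester away from 13: carbamate cleavage, ester hydrolysis, decarboxylation and dehydrogenation all precede the two final halogenations.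
- Comparison: the chosen strategy gives the aromatic indole directly from the ring-forming step, with no redox or decarboxylation tail.

**Alternative 2: ynamide diyne plus acetylene (2+2+2) benzannulation.** The disconnection is C3a–C7a, C4–C5 and C6–C7: the whole benzene ring is assembled from three alkynes. In the forward step the silyl-capped ynamide diyne A5 and acetylene A6 would combine under rhodium catalysis to give 1-tosyl-4,7-bis(trimethylsilyl)indoline A7.
- For: the step is catalytic and mild; the two silyl groups mark C4 and C7 unambiguously; alkyne cyclotrimerization is better understood and more predictable than a diradical cascade. On reliability of the ring-forming event it is stronger.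
- Against: silyl groups on both diyne termini crowd the metallacycle and slow insertion of A6. The bromines are not delivered by the cyclization, so a double ipso-bromodesilylation is needed on a ring whose position para to nitrogen is itself activated. The indoline must then be dehydrogenated and the tosyl group removed before 13 is reached. Together with the preparation of A5 this is the longest of the four routes.
- Comparison: the chosen strategy forms both C–Br bonds in the same step that closes the ring, at the indole oxidation level.

**Alternative 3: dibromothiophene dioxide Diels–Alder onto an enecarbamate.** The disconnection is C3a–C4 and C7–C7a. In the forward step 2,5-dibromothiophene 1,1-dioxide A8 would act as electron-poor diene towards tert-butyl 2,3-dihydro-1H-pyrrole-1-carboxylate A9. Cheletropic loss of the sulfone bridge would give the racemic cis-fused dibromo tetrahydroindole A10.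
- For: the electronic pairing is well matched; the bromines at the diene termini map directly onto C4 and C7; both partners are made in one or two steps. On step count to 13 it is at least as short as the chosen route, probably shorter.
- Against: A10 lies four hydrogens above the indole oxidation level, and two stereocenters are made only to be destroyed. The cyclohexadiene can aromatize by another path: a 1,5-hydrogen shift places hydrogen and bromine on the same sp3 carbon, and dehydrobromination then erases one of the bromines that the route exists to install. The dioxide A8 also dimerizes in competition with the cycloaddition.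
- Comparison: the chosen strategy needs no oxidation state adjustment after ring formation and makes both C–Br bonds on an already aromatic ring, where they cannot be eliminated.

Key step: step 5

## Route

Assumption: the temperature and dilution given for step 5 are estimates reasoned from the geometry of five-membered-ring-fused enediynes and would be set by experiment.

Step 1
Reactants: 1 3-bromo-1-(triisopropylsilyl)-1H-pyrrole
Product: 3 3-bromo-1-(phenylsulfonyl)-1H-pyrrole, via 3-bromo-1H-pyrrole 2 (not isolated)
Conditions: n-Bu4NF (1.05 equiv), THF, 0 °C, 15 min; then PhSO2Cl (1.5 equiv), powdered NaOH (4 equiv), CH2Cl2, 0 °C to rt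
Reagents that add atoms: benzenesulfonyl chloride, O=S(=O)(Cl)c1ccccc1
Why: Fluoride cleaves the N–Si bond, and the acid-sensitive pyrrole 2 is not isolated but N-sulfonylated at once under solid–liquid phase-transfer conditions, the tetrabutylammonium ion already present serving as the transfer cation; this is a protecting-group exchange by desilylation and N-sulfonylation.

Step 2
Reactants: 3 3-bromo-1-(phenylsulfonyl)-1H-pyrrole
Product: 5 3-bromo-2-iodo-1-(phenylsulfonyl)-1H-pyrrole, via 3-bromo-2-lithio-1-(phenylsulfonyl)pyrrole 4 (not isolated)
Conditions: LiN(i-Pr)2 (1.1 equiv), THF, −78 °C, 30 min; then I2 (1.2 equiv) in THF, −78 °C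
Reagents that add atoms: iodine, II
Why: Directed lithiation: C2–H, flanked by the sulfonylated nitrogen and the bromine, is the kinetically most acidic position, and iodine is a fast enough electrophile to trap the C2 anion at −78 °C before it can relay to C5 or trigger bromine migration.

Step 3
Reactants: 5 3-bromo-2-iodo-1-(phenylsulfonyl)-1H-pyrrole; 6 trimethylsilylacetylene
Product: 8 1-(phenylsulfonyl)-2,3-bis[(trimethylsilyl)ethynyl]-1H-pyrrole, via 2-alkynyl-3-bromopyrrole 7 (not isolated)
Conditions: 6 (4 equiv), PdCl2(PPh3)2 (5 mol %), CuI (10 mol %), Et3N/DMF (1:2), degassed, rt 2 h, then 80 °C (sealed tube), 12–16 h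
Reagents that add atoms: trimethylsilylacetylene, C[Si](C)(C)C#C
Why: Twofold Sonogashira coupling: zerovalent palladium inserts into the C2–I bond at room temperature, and into the C3–Br bond of 7 on heating, where the electron-withdrawing sulfonyl group and the new ortho alkynyl group assist oxidative addition. Two molecules of 6 are taken up, one at each carbon–halogen bond, and the silyl caps prevent alkyne homocoupling at the product stage.

Step 4
Reactants: 8 1-(phenylsulfonyl)-2,3-bis[(trimethylsilyl)ethynyl]-1H-pyrrole
Product: 9 2,3-diethynyl-1-(phenylsulfonyl)-1H-pyrrole
Conditions: K2CO3 (0.2 equiv), MeOH/THF (1:1), 0 °C, 30 min; used promptly as a cold solution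
Reagents that add atoms: none
Why: Catalytic methoxide cleaves both C(sp)–Si bonds by protodesilylation far faster than it attacks the N–S bond at 0 °C; the terminal diyne is kept cold and in solution because aryl diynes of this kind oligomerize on storage.

Step 5
Reactants: 9 2,3-diethynyl-1-(phenylsulfonyl)-1H-pyrrole; 10 bromotrichloromethane
Product: 12 4,7-dibromo-1-(phenylsulfonyl)-1H-indole, via indole-4,7-diyl diradical 11 (not isolated)
Conditions: 10 as the solvent and bromine donor (degassed, about 3 mM in 9), sealed heavy-walled tube, 200–220 °C, dark
Reagents that add atoms: bromotrichloromethane, BrC(Cl)(Cl)Cl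
Why: This is a thermal Bergman cycloaromatization: the pyrrole C2=C3 bond is the ene, the termini of the two ethynyl groups join through their in-plane π orbitals to make the future C5–C6 bond, and the inner alkyne carbons become the σ radicals of 11 at C4 and C7. The closest known reaction type is the cycloaromatization of arene- and heteroarene-fused enediynes in perhalomethanes, where each aryl radical takes a halogen atom from the medium. The one ring formed is the six-membered carbocycle, closed by C1–C6 bond formation across the hexa-3-ene-1,5-diyne unit; because the five-membered ring splays the alkynes apart, a higher temperature than for a benzo-fused enediyne is planned. No stereocenter is formed. Two molecules of 10 are consumed for each molecule of 9, one bromine atom being transferred to C4 and one to C7, and the two trichloromethyl radicals left over should end as hexachloroethane. The selectivity needed is bromine over chlorine and hydrogen at both radical sites: the C–Br bond of 10 is much weaker than its C–Cl bonds and 10 is the medium itself, so bromine-atom transfer to an aryl radical should outrun reopening of 11, attack of the C7 radical on the neighbouring sulfonyl phenyl ring and hydrogen abstraction. The phenylsulfonyl group has no weak C–H bond and makes the pyrrole too electron-poor for the electrophilic trichloromethyl radicals. High dilution keeps radical-chain addition of 10 across the terminal alkynes of unreacted 9 behind the unimolecular cyclization.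

Step 6
Reactants: 12 4,7-dibromo-1-(phenylsulfonyl)-1H-indole
Product: 13 4,7-dibromo-1H-indole
Conditions: NaOH (2 M aq), 1,4-dioxane, 70 °C
Reagents that add atoms: none
Why: Hydroxide attacks sulfur and expels the indolide, a good leaving group made better by the peri bromine at C7, which strains the N–S bond; aryl bromides are inert to these conditions (N-desulfonylation by hydrolysis).

Step 7
Reactants: 13 4,7-dibromo-1H-indole
Product: 14 4,7-dibromo-3-chloro-1H-indole
Conditions: NCS (1.0 equiv), DMF, 0 °C to rt, dark
Reagents that add atoms: N-chlorosuccinimide, O=C1CCC(=O)N1Cl
Why: Electrophilic aromatic substitution at C3, the enamine-like and most nucleophilic carbon of the indole; one equivalent of reagent and the deactivated benzenoid ring should stop the reaction at the monochloride.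

Step 8
Reactants: 14 4,7-dibromo-3-chloro-1H-indole
Product: 15 2,4,7-tribromo-3-chloro-1H-indole
Conditions: NBS (1.0 equiv), CH2Cl2, 0 °C, dark
Reagents that add atoms: N-bromosuccinimide, O=C1CCC(=O)N1Br
Why: Electrophilic bromination of a 3-substituted indole at C2, either directly or by attack at C3 and 1,2-shift of bromine (the better bridging halogen) followed by loss of the C2 proton; C5 and C6 are deactivated by the adjacent bromines, so C2 is the only site left.

## Compound list

1 | 3-bromo-1-(triisopropylsilyl)-1H-pyrrole | CC(C)[Si](C(C)C)(C(C)C)n1ccc(Br)c1 | starting material
2 | 3-bromo-1H-pyrrole | Brc1cc[nH]c1 | intermediate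
3 | 3-bromo-1-(phenylsulfonyl)-1H-pyrrole | O=S(=O)(c1ccccc1)n1ccc(Br)c1 | intermediate
4 | 3-bromo-2-lithio-1-(phenylsulfonyl)-1H-pyrrole | [Li]c1c(Br)ccn1S(=O)(=O)c1ccccc1 | intermediate
5 | 3-bromo-2-iodo-1-(phenylsulfonyl)-1H-pyrrole | O=S(=O)(c1ccccc1)n1ccc(Br)c1I | intermediate
6 | trimethylsilylacetylene | C[Si](C)(C)C#C | starting material
7 | 3-bromo-1-(phenylsulfonyl)-2-[(trimethylsilyl)ethynyl]-1H-pyrrole | C[Si](C)(C)C#Cc1c(Br)ccn1S(=O)(=O)c1ccccc1 | intermediate
8 | 1-(phenylsulfonyl)-2,3-bis[(trimethylsilyl)ethynyl]-1H-pyrrole | C[Si](C)(C)C#Cc1ccn(S(=O)(=O)c2ccccc2)c1C#C[Si](C)(C)C | intermediate
9 | 2,3-diethynyl-1-(phenylsulfonyl)-1H-pyrrole | C#Cc1ccn(S(=O)(=O)c2ccccc2)c1C#C | intermediate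
10 | bromotrichloromethane | BrC(Cl)(Cl)Cl | starting material
11 | 1-(phenylsulfonyl)-1H-indole-4,7-diyl (σ,σ-diradical) | O=S(=O)(c1ccccc1)n1ccc2[c]ccc[c]21 | intermediate
12 | 4,7-dibromo-1-(phenylsulfonyl)-1H-indole | O=S(=O)(c1ccccc1)n1ccc2c(Br)ccc(Br)c21 | intermediate
13 | 4,7-dibromo-1H-indole | Brc1ccc(Br)c2[nH]ccc12 | intermediate
14 | 4,7-dibromo-3-chloro-1H-indole | Clc1c[nH]c2c(Br)ccc(Br)c12 | intermediate
15 | 2,4,7-tribromo-3-chloro-1H-indole | Clc1c(Br)[nH]c2c(Br)ccc(Br)c12 | target

## Step count and risk

Total step count: 8. Longest linear sequence: 8 steps, from 1 to 15.

**Step 5 (key step).** The most likely failure is that bimolecular radical chemistry overtakes the unimolecular ring closure. Every productive event releases two trichloromethyl radicals, which can add to the terminal alkynes of unreacted 9 and start a chain addition of 10. Alternatively 9 may oligomerize before it reaches the temperature at which its splayed alkyne termini can bond. Incomplete trapping at one of the two radical sites is a lesser concern in neat 10. The fallback gives up the enediyne construction of the benzene ring and makes 13 by a Bartoli indole synthesis. Commercial 1,4-dibromo-2-nitrobenzene F1 is treated with CH2=CHMgBr (3 equiv) in THF at −40 °C. The bromine ortho to the nitro group is the substituent this reaction requires, and the [3,3] shift can only engage the one free ortho carbon, so the bromines end at C4 and C7. This fallback does not set out from a numbered compound of the route: its starting point is F1. It comes back to the route at 13, and steps 7 and 8 follow unchanged.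

**Step 8.** The risk is loss of halogen fidelity. Attack of the bromine electrophile at C3, ipso to chlorine, followed by migration or expulsion of the wrong halogen would scramble the 2,3-dihalide, and the acid-sensitive product may degrade if traces of acid build up during the reaction. The fallback fixes the C2 bromine by deprotonation instead of electrophilic substitution and lets chlorine enter the one open azole position last. It sets out from 12. LiN(i-Pr)2 in THF at −78 °C gives 4,7-dibromo-2-lithio-1-(phenylsulfonyl)-1H-indole F2, which is quenched in the same flask with BrCCl2CCl2Br to 2,4,7-tribromo-1-(phenylsulfonyl)-1H-indole F3. NaOH in aqueous dioxane then gives 2,4,7-tribromo-1H-indole F4, and NCS in DMF chlorinates C3. It comes back to the route at 15.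

**Step 3.** The risk is stalling after the first coupling: oxidative addition into the C3–Br bond of 7 is slow, while 6 is consumed by copper-mediated dimerization. The fallback activates the electrophile instead of forcing the catalyst. It sets out from 5. Copper-catalysed halide exchange (CuI 5 mol %, NaI 2 equiv, trans-N,N'-dimethylcyclohexane-1,2-diamine 10 mol %, 1,4-dioxane, 110 °C) gives 2,3-diiodo-1-(phenylsulfonyl)-1H-pyrrole F5. Both C–I bonds then couple with 6 at room temperature under the catalyst system of step 3. It comes back to the route at 8.

**Step 2.** The risk is erosion of regiochemistry: proton transfer between 4 and unreacted 3 can relay the anion to the less hindered C5, or bromine can migrate, before the iodine quench. The fallback replaces deprotonation by electrophilic substitution on the unprotected pyrrole, and so replaces steps 1 and 2 together. It sets out from 1. n-Bu4NF in THF at 0 °C releases 2; the solution is cooled to −78 °C and N-iodosuccinimide (1.0 equiv) is added. Iodination is expected at the α position next to the bromine, as in 3-halothiophenes, giving 3-bromo-2-iodo-1H-pyrrole F6, which is not isolated but sulfonylated at once with powdered NaOH and PhSO2Cl. It comes back to the route at 5.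

## Further compounds

F1 | step 5 | 1,4-dibromo-2-nitrobenzene | O=[N+]([O-])c1cc(Br)ccc1Br
F2 | step 8 | 4,7-dibromo-2-lithio-1-(phenylsulfonyl)-1H-indole | [Li]c1cc2c(Br)ccc(Br)c2n1S(=O)(=O)c1ccccc1
F3 | step 8 | 2,4,7-tribromo-1-(phenylsulfonyl)-1H-indole | O=S(=O)(c1ccccc1)n1c(Br)cc2c(Br)ccc(Br)c21
F4 | step 8 | 2,4,7-tribromo-1H-indole | Brc1cc2c(Br)ccc(Br)c2[nH]1
F5 | step 3 | 2,3-diiodo-1-(phenylsulfonyl)-1H-pyrrole | O=S(=O)(c1ccccc1)n1ccc(I)c1I
F6 | step 2 | 3-bromo-2-iodo-1H-pyrrole | Brc1cc[nH]c1I
A1 | alternative 1 | 3,6-dibromo-2-(trimethylsilyl)phenyl trifluoromethanesulfonate | C[Si](C)(C)c1c(Br)ccc(Br)c1OS(=O)(=O)C(F)(F)F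
A2 | alternative 1 | 3,6-dibromobenzyne | BrC1=CC=C(Br)C#C1
A3 | alternative 1 | methyl 2-[(tert-butoxycarbonyl)amino]acrylate | C=C(NC(=O)OC(C)(C)C)C(=O)OC
A4 | alternative 1 | 1-tert-butyl 2-methyl 4,7-dibromoindoline-1,2-dicarboxylate (racemic) | COC(=O)C1Cc2c(Br)ccc(Br)c2N1C(=O)OC(C)(C)C
A5 | alternative 2 | 4-methyl-N-[4-(trimethylsilyl)but-3-yn-1-yl]-N-[(trimethylsilyl)ethynyl]benzenesulfonamide | Cc1ccc(cc1)S(=O)(=O)N(CCC#C[Si](C)(C)C)C#C[Si](C)(C)C
A6 | alternative 2 | acetylene | C#C
A7 | alternative 2 | 1-tosyl-4,7-bis(trimethylsilyl)indoline | Cc1ccc(cc1)S(=O)(=O)N1CCc2c([Si](C)(C)C)ccc([Si](C)(C)C)c21
A8 | alternative 3 | 2,5-dibromothiophene 1,1-dioxide | O=S1(=O)C(Br)=CC=C1Br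
A9 | alternative 3 | tert-butyl 2,3-dihydro-1H-pyrrole-1-carboxylate | CC(C)(C)OC(=O)N1CCC=C1
A10 | alternative 3 | tert-butyl cis-4,7-dibromo-2,3,3a,7a-tetrahydro-1H-indole-1-carboxylate (racemic) | CC(C)(C)OC(=O)N1CC[C@@H]2C(Br)=CC=C(Br)[C@H]12
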